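**Assumptions (one line):** L‑tyrosinol hydrochloride and (E)‑dec‑2‑enoic acid are bought; target atoms are labelled C1 (CH–N), C2 (CH2), C3 (bridgehead C–OH), C4 (C=O), C5 (bridgehead CH), C6 (CHOH), C7/C8 (epoxide CH, C8 on C3), C9 (CHOH). The route is designed on paper and has not been run.

## Retrosynthetic overview

1. Ring A is closed last: the C5–C9 bond comes from an intramolecular aldol of keto‑aldehyde **9** (sets C5 and C9).
2. **9** comes from cyclic vinylogous ester **6** by directed epoxidation (C7, C8), epoxide‑controlled reduction (C6), enol‑ether hydrolysis (frees C4=O) and oxidation at C9.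
3. **6** comes from p‑quinol **4**: the C9–OH adds to one enone arm (oxa‑Michael; C1 chooses the arm and so fixes C3), then the adduct is dehydrogenated.
4. **4** comes from phenol **3** by singlet‑oxygen [4+2] cycloaddition across the ring (1,4‑endoperoxide → C3–O bond and dearomatised ring B).
5. **3** = L‑tyrosinol + (E)‑dec‑2‑enoic acid. Ring order: ring B (arene → dienone by [4+2]) → temporary pyran → epoxide → ring A.

## Route

**Step 1**
Reactants: **1** L‑tyrosinol hydrochloride; **2** (E)‑dec‑2‑enoic acid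
Product: **3** (E)‑N‑[(2S)‑1‑hydroxy‑3‑(4‑hydroxyphenyl)propan‑2‑yl]dec‑2‑enamide
Conditions: EDC·HCl, HOBt, i‑Pr2NEt, DMF, 0 °C → rt
Reagents that add atoms: none (the acyl group comes from **2**)
Why: Carbodiimide amide coupling; the amine is far more nucleophilic than the phenol or primary alcohol, and the C1 stereocentre (bought) is untouched.

**Step 2**
Reactants: **3**
Product: **4** (E)‑N‑[(2S)‑1‑hydroxy‑3‑(1‑hydroxy‑4‑oxocyclohexa‑2,5‑dien‑1‑yl)propan‑2‑yl]dec‑2‑enamide (p‑quinol)
Conditions: O2, hν (visible), rose bengal (cat.), MeOH, 0 °C; then Me2S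
Reagents that add atoms: dioxygen, O=O (one O is kept as the C3–OH)
Why: [4+2] cycloaddition of singlet oxygen across the ipso/para carbons gives the 1,4‑endoperoxide, which opens to the 4‑hydroperoxy‑dienone and is reduced by Me2S; C3 still carries two identical enone arms, so no stereocentre is created yet.

**Step 3**
Reactants: **4**
Product: **5** (E)‑N‑[(3S,4aS,8aS)‑4a‑hydroxy‑7‑oxo‑3,4,4a,7,8,8a‑hexahydro‑2H‑chromen‑3‑yl]dec‑2‑enamide (cis‑fused; amide cis to the 4a‑OH)
Conditions: CSA (10 mol %), CH2Cl2, rt (equilibrating)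
Reagents that add atoms: none
Why: Reversible 6‑exo intramolecular oxa‑Michael addition; C1 selects the enone arm because the cis‑fused chair with amide and angular OH both equatorial is favoured (estimated ~1 kcal/mol), which fixes C3; acid keeps the amide N from competing.

**Step 4**
Reactants: **5**
Product: **6** (E)‑N‑[(3S,4aS)‑4a‑hydroxy‑7‑oxo‑3,4,4a,7‑tetrahydro‑2H‑chromen‑3‑yl]dec‑2‑enamide (cyclic vinylogous ester)
Conditions: TMSOTf, Et3N, CH2Cl2, −78 → 0 °C; then Pd(OAc)2, O2, DMSO/MeCN, rt; 1 M HCl work‑up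
Reagents that add atoms: none
Why: Saegusa–Ito dehydrogenation; C5 is the only enolisable position and the only β‑H is on C4, so the product is the β‑alkoxy enone, which puts C4 at the ketone oxidation level while C3 is retained (silyl groups on OH/NH are lost on work‑up).

**Step 5**
Reactants: **6**
Product: **7** (E)‑N‑[(3S,4aS,5S,6R)‑5,6‑epoxy‑4a‑hydroxy‑7‑oxo‑3,4,4a,5,6,7‑hexahydro‑2H‑chromen‑3‑yl]dec‑2‑enamide (epoxide cis to the 4a‑OH)
Conditions: t‑BuOOH (decane), DBU, CH2Cl2, 0 °C
Reagents that add atoms: tert‑butyl hydroperoxide, CC(C)(C)OO (one O)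
Why: Weitz–Scheffer nucleophilic epoxidation; only the simple enone reacts (the vinylogous‑ester arm and the enamide are deactivated), and the peroxide is delivered syn to the free tertiary OH (H‑bond) and anti to the ring CH2, setting C7/C8 cis to the C3–OH.

**Step 6**
Reactants: **7**
Product: **8** (E)‑N‑[(2S)‑1‑[(1S,2S,5S,6S)‑2,5‑dihydroxy‑3‑oxo‑7‑oxabicyclo[4.1.0]heptan‑2‑yl]‑3‑hydroxypropan‑2‑yl]dec‑2‑enamide (in equilibrium with its six‑membered hemiketal)
Conditions: NaBH4, CeCl3·7H2O, MeOH, −78 °C; then aq. oxalic acid, THF, 0 °C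
Reagents that add atoms: water, O (becomes the C4 ketone oxygen)
Why: Luche 1,2‑reduction with hydride arriving anti to the epoxide oxygen gives the cis‑epoxy alcohol (C6); mild acid then hydrolyses the enol ether to the β‑hydroxy ketone, freeing C4=O and the C9 alcohol, and is kept mild to avoid Stork–Danheiser dehydration.

**Step 7**
Reactants: **8**
Product: **9** (E)‑N‑[(2S)‑1‑[(1S,2S,5S,6S)‑2,5‑dihydroxy‑3‑oxo‑7‑oxabicyclo[4.1.0]heptan‑2‑yl]‑3‑oxopropan‑2‑yl]dec‑2‑enamide (keto‑aldehyde, used crude)
Conditions: TEMPO (cat.), PhI(OAc)2, CH2Cl2, rt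
Reagents that add atoms: none
Why: TEMPO/PhI(OAc)2 oxidation is selective for the primary alcohol (via the open form) over the secondary and tertiary hydroxyls and does not touch the epoxide or alkene.

**Step 8**
Reactants: **9**
Product: **10** (E)‑N‑[(1S,2S,4S,5S,6S,7R,8S)‑1,5,7‑trihydroxy‑10‑oxo‑3‑oxatricyclo[4.3.1.0²,⁴]decan‑8‑yl]dec‑2‑enamide
Conditions: MgBr2·OEt2, i‑Pr2NEt, CH2Cl2, −20 → 0 °C
Reagents that add atoms: none
Why: Intramolecular aldol via the Mg enolate (C5 is the only enolisable carbon); the tether forces C9 onto the C2 face of C5 with the amide exo on a chair ring A, and the chelated closed transition state places the C9–OH syn to the C4 carbonyl. The bridgehead product cannot dehydrate, so it is the sink.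

## Compound list

1 | L‑tyrosinol (used as HCl salt) | N[C@@H](Cc1ccc(O)cc1)CO | starting material
2 | (E)‑dec‑2‑enoic acid | CCCCCCC/C=C/C(=O)O | starting material
3 | N‑decenoyl‑L‑tyrosinol | CCCCCCC/C=C/C(=O)N[C@@H](Cc1ccc(O)cc1)CO | intermediate
4 | p‑quinol | CCCCCCC/C=C/C(=O)N[C@@H](CC1(O)C=CC(=O)C=C1)CO | intermediate
5 | cis‑fused hexahydrochromen‑7‑one (oxa‑Michael adduct) | CCCCCCC/C=C/C(=O)N[C@H]1C[C@]2(O)C=CC(=O)C[C@@H]2OC1 | intermediate
6 | cyclic vinylogous ester dienone | CCCCCCC/C=C/C(=O)N[C@H]1C[C@]2(O)C=CC(=O)C=C2OC1 | intermediate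
7 | epoxy vinylogous ester | CCCCCCC/C=C/C(=O)N[C@H]1C[C@]2(O)[C@H]3O[C@H]3C(=O)C=C2OC1 | intermediate
8 | epoxy‑diol ketone with primary alcohol | CCCCCCC/C=C/C(=O)N[C@H](CO)C[C@@]1(O)C(=O)C[C@H](O)[C@@H]2O[C@@H]21 | intermediate
9 | keto‑aldehyde | CCCCCCC/C=C/C(=O)N[C@H](C=O)C[C@@]1(O)C(=O)C[C@H](O)[C@@H]2O[C@@H]21 | intermediate
10 | (E)‑N‑[(1S,2S,4S,5S,6S,7R,8S)‑1,5,7‑trihydroxy‑10‑oxo‑3‑oxatricyclo[4.3.1.0²,⁴]decan‑8‑yl]dec‑2‑enamide | CCCCCCC/C=C/C(=O)N[C@H]1C[C@@]2(O)C(=O)[C@H]([C@H](O)[C@@H]3O[C@@H]32)[C@H]1O | target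

## Summary

Total steps: 8. Longest linear sequence: 8 (from L‑tyrosinol).

Steps most likely to fail, with fallbacks:

1. **Step 3 (arm‑selective oxa‑Michael).** The preference for the desired diastereomer is only my conformational estimate, so the dr may be modest. Fallback: relay through the aldehyde oxidation level instead. Oxidise **4** with TEMPO/PhI(OAc)2; the resulting spiro‑lactol adds to the dienone to give a rigid 2,7‑dioxabicyclo[2.2.1]heptane acetal with the amide exo. Carry that cage through steps 4–6; hydrolysis then gives **9** directly.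
2. **Step 4 (dehydrogenation of a β‑alkoxy ketone).** Retro‑oxa‑Michael or β‑alkoxide loss may compete. Fallback: bring the C4 oxygen in on the arene. Make the 7‑hydroxychroman‑3‑amide from a 2,4‑dioxygenated phenylalaninol (Negishi coupling of the L‑serine‑derived iodoalanine zinc reagent, then Mitsunobu ring closure) so that the singlet‑oxygen [4+2] gives **6** directly; the cost is that C3 is then set by facial selectivity in the cycloaddition.
3. **Step 8 (aldol).** Risks are β‑elimination of the C6–OH, epimerisation of the α‑amido aldehyde, or the C9 epimer. Fallback: intramolecular Mukaiyama aldol. Silylate the C3/C6 hydroxyls (TESOTf), form the TMS enol ether of the C4 ketone (single regiochemistry), cyclise with MgBr2 or BF3·OEt2, then remove silyl groups with HF·pyridine.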